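(The earlier runs and the new flask are simulated for substances that don't exist.)

Keep the books in the fraction of Q left, not in the X made.

| flask | Q | J | temperature | remark | time |
|---|---|---|---|---|---|
| epsilon | 20 mM | 1.7 equiv | 45 °C | run made earlier |  |
| gamma | 20 mM | 3.8 equiv | 88 °C | run made earlier |  |
| theta | 40 mM | 2.5 equiv | 45 °C | run made earlier |  |
| Saturday's | 20 mM | 2.50 equiv | 125 °C |  | 6.0 min |
| Wednesday's | 20 mM | 2.50 equiv | 50 °C |  | 6.0 min |
| Tuesday's | 20 mM | 2.50 equiv | 75 °C |  | 6.0 min |
| Friday's | 20 mM | 2.50 equiv | 100 °C |  | 6.0 min |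

| run | time / min | X / % | Q / % |
|---|---|---|---|
| epsilon | 25.0 | 57.2 | 7.7 |
| epsilon | 50.0 | 58.1 | 3.1 |
| epsilon | 120 | 54.4 | 0.6 |
| epsilon | 300 | 46.7 | 0 |
| gamma | 10.0 | 9.0 | 0 |
| gamma | 20.0 | 3.5 | 0.5 |
| gamma | 30.0 | 0.7 | 0.3 |
| gamma | 40.0 | 1.2 | 0.9 |
| theta | 25.0 | 51.2 | 0 |
| theta | 50.0 | 43.2 | 0.2 |
| theta | 120 | 32.5 | 0 |
| theta | 300 | 20.7 | 0.1 |

(standard deviation of a reading: 0.5 percentage points)

* which flask leads in amount of X, in percent of the Q charged ("all alike" within 1.5 percentage points) (Saturday's / Wednesday's / Tuesday's / Friday's / all alike)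
* how much X is there at the end, in percent of the Q charged: Saturday's
* how much X is there at the end, in percent of the Q charged: Wednesday's
* how much X is there at the end, in percent of the Q charged: Tuesday's
* how much X is there at the end, in percent of the Q charged: Friday's

- the analysis behind the earlier runs scatters by 0.5 percentage points, standard deviation

In the first instants Q and J meet and X begins to form. The epsilon run at 25.0 min has 7.7% of Q left and 57.2% of X, so s reads 0.620 there, the X found per Q gone (the selectivity). Let q be the fraction of Q left and f the fraction of the X made that still stands; then X = s × (1 − q) × f.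

The middle of the run is the fall of q. In a rough pseudo-first-order reckoning, with J counted at its charge, ln(1/q) grows with J charge times time. Wednesday's has 0.353 of the epsilon run's product at 25.0 min. An assumed doubling per 10 degrees adds a factor 1.41 from 45 °C to 50 °C. So q = 27.8% for Wednesday's. But the epsilon run's second stretch of the same length took only 0.910 off ln(1/q), less than the first stretch's 2.56. In the epsilon run the early minutes therefore count for more than the average, and the q reckoned for Wednesday's probably stands high.

Towards the end the earlier runs show X falling, and f measures that. With Q at 0%, the theta run keeps 0.404 of its X from 25.0 min to 300 min. The gamma run at 10.0 min, hotter and richer in J, has f = 0.145 if s is taken over from the epsilon run. The epsilon run keeps 0.936 of its X over 70.0 min, so the reckoning here takes f as one for the 6.0 min of Wednesday's. With that, it gives Wednesday's 44.7% of X.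

The forecast names Wednesday's as leader, with 41% there (range 29% to 52%), a little less than the reckoning here. It puts Tuesday's at 32%, Friday's at 11% and Saturday's at 0.5%, and of the gamma run it says “Back-extrapolation puts the X selectivity there at only about 30%”.

The flasks give 58.0% in Wednesday's, 51.0% in Tuesday's, 33.1% in Friday's and 18.3% in Saturday's, so Wednesday's leads.

    Q + J → X + G (k = 0.210 L mol⁻¹ s⁻¹, Ea = 69.0 kJ mol⁻¹)
    Q + J → L + G (k = 0.0950 L mol⁻¹ s⁻¹, Ea = 66.0 kJ mol⁻¹)
    J + X → E + G (k = 0.0150 L mol⁻¹ s⁻¹, Ea = 69.0 kJ mol⁻¹)
    J + L → E + G (k = 0.00630 L mol⁻¹ s⁻¹, Ea = 81.0 kJ mol⁻¹)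
    J + G ⇌ Z, settled at all times (K = 320 L mol⁻¹, ΔH = 11.0 kJ mol⁻¹)
    (constants at 50 °C)

Wednesday's ended with 8.43% of Q left, less than the reckoned q, and s, with f at one, turns that into 56.8% against its 58.0%. The neighbour, Wednesday's charge held at 25 °C for the same time, ended with 58.5% of Q left, so s, with f at one, gives 25.7%, and that flask held 27.4% of X.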